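**Plan**

- Retrosynthesis: the anisate C–O bond is cut first, then the C6–O bond (back to a 6,8-dien-10-one), then the C10–C1 bond of the seven-membered ring, then the cyclopropane bonds C6–C7/C7–C8, the C6=C8 alkene, and last the five-membered ring, which is traced to (S)-terpinen-4-ol.
- Forward: ozonolysis/aldol ring contraction of the terpinenol gives the cyclopentene with C4 and the C6 aldehyde; Z-olefination and cyclopropanation add C7, C8 and C10, a diazomethyl unit adds C9; the seven-membered ring is formed last, from the cyclopropane.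
- Enabling feature: in the seven-membered ring C1–C5–C6–C7–C8–C9–C10 the ketone C10 lies between the C8=C9 alkene and quaternary C1, and C7 is a lone CH2 between C8 and C6. With C5=C6 unsaturated this ring is a cyclohepta-2,5-dienone, the [3,3] product of a cyclopropane (C6, C7, C8) that carries, cis to each other, a ketene (C9=C10=O) on C8 and the cyclopentene C5=C1 on C6.
- Stereochemistry: C4 from the chiral pool; the cyclopropane carbons C6/C8 by reagent-controlled asymmetric cyclopropanation; C1 by stereospecific transfer in the boat [3,3] shift; C5 by thermodynamic protonation (trans ring fusion); C6 by 1,6-borylation anti to the angular methyl.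

Key step: step 8

Remark: atoms carry daucane numbers (C1 methyl-bearing ring-fusion carbon, C2/C3 ring CH2, C4 carbinol carbon, C5 ring-fusion CH, C6 acyloxy carbon, C7 CH2, C8 methyl-bearing alkene carbon, C9 alkene CH, C10 ketone carbon; β is the face of the C1 methyl, α the other face); (S)-terpinen-4-ol is assumed to be used in enantiomerically enriched commercial form.

**Step 1**
Reactants: 1 (S)-terpinen-4-ol; 2 triethylsilyl trifluoromethanesulfonate
Product: 3 triethyl{[(1S)-4-methyl-1-(propan-2-yl)cyclohex-3-en-1-yl]oxy}silane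
Conditions: Et3SiOTf, 2,6-lutidine, CH2Cl2, 0 °C to rt
Reagents that add atoms: triethylsilyl trifluoromethanesulfonate (2), CC[Si](CC)(CC)OS(=O)(=O)C(F)(F)F
Why: Silyl triflate/lutidine silylation of a hindered tertiary alcohol is standard, leaves the future C4 stereocentre untouched, and masks the hydroxyl against β-elimination, lactonisation and ketene capture later on.

**Step 2**
Reactants: 3 silyl ether; 4 ozone
Product: 6 (5R)-2-methyl-5-(propan-2-yl)-5-[(triethylsilyl)oxy]cyclopent-1-ene-1-carbaldehyde, via keto aldehyde 5 (not isolated)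
Conditions: O3, CH2Cl2, −78 °C; Me2S, −78 °C to rt; then piperidine (0.3 equiv), AcOH (0.3 equiv), toluene, 60 °C
Reagents that add atoms: ozone (4), [O-][O+]=O
Why: Ozonolysis of the ring alkene gives the 6-oxoheptanal 5, and the amine/acid-catalysed intramolecular aldol condensation (aldehyde enamine onto the methyl ketone, five-membered ring closure) should contract the ring to the formylcyclopentene, the free aldol hydroxyl being lost in preference to the silyl ether.

**Step 3**
Reactants: 6 enal; 7 ethyl 2-[bis(2,2,2-trifluoroethoxy)phosphoryl]propanoate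
Product: 8 ethyl (2Z)-2-methyl-3-{(5R)-2-methyl-5-(propan-2-yl)-5-[(triethylsilyl)oxy]cyclopent-1-en-1-yl}prop-2-enoate
Conditions: KN(SiMe3)2, 18-crown-6, THF, −78 °C
Reagents that add atoms: ethyl 2-[bis(2,2,2-trifluoroethoxy)phosphoryl]propanoate (7), CCOC(=O)C(C)P(=O)(OCC(F)(F)F)OCC(F)(F)F
Why: The Still–Gennari variant of the Horner–Wadsworth–Emmons olefination should give the kinetic Z-trisubstituted enoate, with the ring carbon C5 cis to the ester, which is the geometry that later places the two π arms cis on the cyclopropane.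

**Step 4**
Reactants: 8 Z-enoate
Product: 9 (2Z)-2-methyl-3-{(5R)-2-methyl-5-(propan-2-yl)-5-[(triethylsilyl)oxy]cyclopent-1-en-1-yl}prop-2-en-1-ol
Conditions: iBu2AlH (2.5 equiv), CH2Cl2, −78 to 0 °C
Reagents that add atoms: none
Why: 1,2-Reduction of a conjugated ester to the allylic alcohol with iBu2AlH is standard and does not disturb the alkene geometry.

**Step 5**
Reactants: 9 Z-allylic alcohol; 10 diiodomethane
Product: 11 [(1S,2R)-1-methyl-2-{(5R)-2-methyl-5-(propan-2-yl)-5-[(triethylsilyl)oxy]cyclopent-1-en-1-yl}cyclopropyl]methanol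
Conditions: ZnEt2 (2.2 equiv), CH2I2 (4.4 equiv), DME, (4R,5R)-2-butyl-N,N,N′,N′-tetramethyl-1,3,2-dioxaborolane-4,5-dicarboxamide (1.2 equiv), CH2Cl2, −10 °C to rt
Reagents that add atoms: diiodomethane (10), ICI
Why: The Charette asymmetric Simmons–Smith cyclopropanation is hydroxyl-directed (only the allylic alkene reacts) and stereospecific (cis arms retained), and the (4R,5R)-dioxaborolane, which by the established facial model turns (E)-cinnamyl alcohol into the (1S,2S)-cyclopropylmethanol, should deliver CH2 (C7) to the face that sets C8 as (S) and C6 as (R).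

**Step 6**
Reactants: 11 cyclopropylmethanol
Product: 12 (1S,2S)-1-methyl-2-{(5R)-2-methyl-5-(propan-2-yl)-5-[(triethylsilyl)oxy]cyclopent-1-en-1-yl}cyclopropane-1-carboxylic acid
Conditions: TEMPO (0.2 equiv), PhI(OAc)2 (2.2 equiv), MeCN/pH 7 aqueous buffer (1:1), rt
Reagents that add atoms: water, O
Why: Oxoammonium oxidation of the primary alcohol to the aldehyde and, through its hydrate, on to the acid is mild enough for the cyclopropane, the silyl ether and the tetrasubstituted alkene (the descriptor at the ring-bearing carbon changes by priority only).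

**Step 7**
Reactants: 12 acid; 13 1-chloro-N,N,2-trimethylprop-1-en-1-amine; 14 (trimethylsilyl)diazomethane
Product: 16 2-diazo-1-[(1S,2S)-1-methyl-2-{(5R)-2-methyl-5-(propan-2-yl)-5-[(triethylsilyl)oxy]cyclopent-1-en-1-yl}cyclopropyl]ethan-1-one, via acid chloride 15 (not isolated)
Conditions: Ghosez's reagent (1.2 equiv), CH2Cl2, 0 °C to rt; then Me3SiCHN2 (2.5 equiv), THF/MeCN, 0 °C to rt
Reagents that add atoms: (trimethylsilyl)diazomethane (14), C[Si](C)(C)C=[N+]=[N-] (reagent 13, CC(C)=C(Cl)N(C)C, puts chlorine into 15 only)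
Why: The α-chloroenamine makes the hindered acid chloride under neutral conditions, and its acylation of the silyl diazomethane with loss of the silyl group is the usual Arndt–Eistert-type route to a diazomethyl ketone.

**Step 8**
Reactants: 16 diazoketone
Product: 18 (3R,8aS)-6,8a-dimethyl-3-(propan-2-yl)-3-[(triethylsilyl)oxy]-2,3,5,8a-tetrahydroazulen-8(1H)-one, via ketene 17 (not isolated)
Conditions: AgO2CPh (0.1 equiv), Et3N (1.0 equiv), THF, 45 °C, ultrasound
Reagents that add atoms: none
Why: Silver-promoted loss of N2 from 16 triggers the Wolff 1,2-shift of the cyclopropyl carbon C8 (with retention) to give the cis-2-alkenylcyclopropyl ketene 17, whose C9=C10 π bond and the cyclopentene C5=C1 π bond then undergo a concerted [3,3] shift across the breaking C6–C8 cyclopropane bond, forming C10–C1 with release of ring strain. The closest known reaction type is the tandem Wolff/Cope rearrangement of cis-2-vinylcyclopropyl diazomethyl ketones to cyclohepta-2,5-dienones, a ketene variant of the divinylcyclopropane–cycloheptadiene rearrangement. The seven-membered ring is closed by this suprafacial sigmatropic ring expansion of the three-membered ring through the only accessible boat transition state, in which both π arms lie over C7 and the new C5=C6 and C8=C9 double bonds are cis within the ring. The quaternary stereocentre C1 is controlled by the cyclopropane configuration at C6 and C8: in the boat array the ketene carbon can reach only the cyclopentene face on which C8 sits, which for this cyclopropane makes C1 (S), with C10 anti to the C4 oxygen. The step needs the rearrangement to outrun capture of the ketene and to accept the fully substituted terminus C1; the cis arrangement of the arms from steps 3 and 5, the lack of any inward substituent on the sp ketene carbon, the aprotic medium and the silyl mask on the tertiary hydroxyl secure this.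

**Step 9**
Reactants: 18 silyl ether dienone
Product: 19 (3R,8aS)-3-hydroxy-6,8a-dimethyl-3-(propan-2-yl)-2,3,5,8a-tetrahydroazulen-8(1H)-one
Conditions: Bu4NF, AcOH (1:1), THF, 0 °C to rt
Reagents that add atoms: none
Why: Acetic-acid-buffered fluoride should remove the silyl group without the acid that could ionise the tertiary allylic ether and without the strong base that could move the alkenes.

**Step 10**
Reactants: 19 skipped dienone
Product: 20 (3R,3aR,8aS)-3-hydroxy-6,8a-dimethyl-3-(propan-2-yl)-2,3,3a,8a-tetrahydroazulen-8(1H)-one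
Conditions: DBU (0.3 equiv), toluene, rt
Reagents that add atoms: none
Why: Base-catalysed prototropic isomerisation through the extended dienolate (deprotonation at C7, reprotonation at C5) should move C5=C6 into conjugation as C6=C7, and reversible protonation should set C5 under thermodynamic control as the trans-fused 5α-H epimer, which places C6 cis to the small hydroxyl and not to the isopropyl group on the cyclopentane.

**Step 11**
Reactants: 20 conjugated dienone; 21 bis(pinacolato)diboron; 22 sodium perborate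
Product: 25 (3R,3aS,4S,8aS)-3,4-dihydroxy-6,8a-dimethyl-3-(propan-2-yl)-2,3,3a,4,5,8a-hexahydroazulen-8(1H)-one, via allylboronate 23 (not isolated), via hydroxy ketone 24 (not isolated)
Conditions: CuCl (5 mol %), Xantphos (5 mol %), NaOtBu (10 mol %), B2pin2 (1.2 equiv), MeOH (2 equiv), THF, rt; NaBO3·4H2O, THF/H2O, rt; DBU (0.2 equiv), CH2Cl2, rt
Reagents that add atoms: sodium perborate (22), [Na+].[O-]OB=O (the C6 oxygen); bis(pinacolato)diboron (21), CC1(C)OB(OC1(C)C)B1OC(C)(C)C(C)(C)O1 (boron held by 23 only)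
Why: Copper-catalysed 1,6-conjugate borylation of the dienone (the β-carbon C8 is blocked by its methyl) should place boron on C6 from the α face, anti to the C1 methyl that stands 1,3 to the β face, and oxidation with retention followed by base-induced return of the alkene into conjugation should give the 6α-alcohol.

**Step 12**
Reactants: 25 diol enone; 26 4-methoxybenzoyl chloride
Product: 27 (3R,3aS,4S,8aS)-3-hydroxy-6,8a-dimethyl-8-oxo-3-(propan-2-yl)-1,2,3,3a,4,5,8,8a-octahydroazulen-4-yl 4-methoxybenzoate
Conditions: 4-MeOC6H4COCl (1.5 equiv), pyridine, DMAP (0.1 equiv), CH2Cl2, 0 °C to rt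
Reagents that add atoms: 4-methoxybenzoyl chloride (26), COc1ccc(C(=O)Cl)cc1
Why: DMAP-catalysed acylation should take place at the secondary C6 hydroxyl only, the tertiary C4 hydroxyl being too hindered, and the mild base avoids vinylogous β-elimination of the new ester.

**Compound list**

1 | (S)-terpinen-4-ol, (1S)-4-methyl-1-(propan-2-yl)cyclohex-3-en-1-ol | CC1=CC[C@](O)(C(C)C)CC1 | starting material
2 | triethylsilyl trifluoromethanesulfonate | CC[Si](CC)(CC)OS(=O)(=O)C(F)(F)F | starting material
3 | triethyl{[(1S)-4-methyl-1-(propan-2-yl)cyclohex-3-en-1-yl]oxy}silane | CC1=CC[C@](O[Si](CC)(CC)CC)(C(C)C)CC1 | intermediate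
4 | ozone | [O-][O+]=O | starting material
5 | (3S)-6-oxo-3-(propan-2-yl)-3-[(triethylsilyl)oxy]heptanal | CC(=O)CC[C@@](O[Si](CC)(CC)CC)(C(C)C)CC=O | intermediate
6 | (5R)-2-methyl-5-(propan-2-yl)-5-[(triethylsilyl)oxy]cyclopent-1-ene-1-carbaldehyde | CC1=C(C=O)[C@](O[Si](CC)(CC)CC)(C(C)C)CC1 | intermediate
7 | ethyl 2-[bis(2,2,2-trifluoroethoxy)phosphoryl]propanoate | CCOC(=O)C(C)P(=O)(OCC(F)(F)F)OCC(F)(F)F | starting material
8 | ethyl (2Z)-2-methyl-3-{(5R)-2-methyl-5-(propan-2-yl)-5-[(triethylsilyl)oxy]cyclopent-1-en-1-yl}prop-2-enoate | CC1=C(/C=C(/C)C(=O)OCC)[C@](O[Si](CC)(CC)CC)(C(C)C)CC1 | intermediate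
9 | (2Z)-2-methyl-3-{(5R)-2-methyl-5-(propan-2-yl)-5-[(triethylsilyl)oxy]cyclopent-1-en-1-yl}prop-2-en-1-ol | CC1=C(/C=C(/C)CO)[C@](O[Si](CC)(CC)CC)(C(C)C)CC1 | intermediate
10 | diiodomethane | ICI | starting material
11 | [(1S,2R)-1-methyl-2-{(5R)-2-methyl-5-(propan-2-yl)-5-[(triethylsilyl)oxy]cyclopent-1-en-1-yl}cyclopropyl]methanol | CC1=C([C@@H]2C[C@]2(C)CO)[C@](O[Si](CC)(CC)CC)(C(C)C)CC1 | intermediate
12 | (1S,2S)-1-methyl-2-{(5R)-2-methyl-5-(propan-2-yl)-5-[(triethylsilyl)oxy]cyclopent-1-en-1-yl}cyclopropane-1-carboxylic acid | CC1=C([C@@H]2C[C@]2(C)C(=O)O)[C@](O[Si](CC)(CC)CC)(C(C)C)CC1 | intermediate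
13 | 1-chloro-N,N,2-trimethylprop-1-en-1-amine (Ghosez's reagent) | CC(C)=C(Cl)N(C)C | starting material
14 | (trimethylsilyl)diazomethane | C[Si](C)(C)C=[N+]=[N-] | starting material
15 | (1S,2S)-1-methyl-2-{(5R)-2-methyl-5-(propan-2-yl)-5-[(triethylsilyl)oxy]cyclopent-1-en-1-yl}cyclopropane-1-carbonyl chloride | CC1=C([C@@H]2C[C@]2(C)C(=O)Cl)[C@](O[Si](CC)(CC)CC)(C(C)C)CC1 | intermediate
16 | 2-diazo-1-[(1S,2S)-1-methyl-2-{(5R)-2-methyl-5-(propan-2-yl)-5-[(triethylsilyl)oxy]cyclopent-1-en-1-yl}cyclopropyl]ethan-1-one | CC1=C([C@@H]2C[C@]2(C)C(=O)C=[N+]=[N-])[C@](O[Si](CC)(CC)CC)(C(C)C)CC1 | intermediate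
17 | 2-[(1S,2R)-1-methyl-2-{(5R)-2-methyl-5-(propan-2-yl)-5-[(triethylsilyl)oxy]cyclopent-1-en-1-yl}cyclopropyl]ethen-1-one (ketene) | CC1=C([C@@H]2C[C@]2(C)C=C=O)[C@](O[Si](CC)(CC)CC)(C(C)C)CC1 | intermediate
18 | (3R,8aS)-6,8a-dimethyl-3-(propan-2-yl)-3-[(triethylsilyl)oxy]-2,3,5,8a-tetrahydroazulen-8(1H)-one | CC1=CC(=O)[C@@]2(C)CC[C@@](O[Si](CC)(CC)CC)(C(C)C)C2=CC1 | intermediate
19 | (3R,8aS)-3-hydroxy-6,8a-dimethyl-3-(propan-2-yl)-2,3,5,8a-tetrahydroazulen-8(1H)-one | CC1=CC(=O)[C@@]2(C)CC[C@@](O)(C(C)C)C2=CC1 | intermediate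
20 | (3R,3aR,8aS)-3-hydroxy-6,8a-dimethyl-3-(propan-2-yl)-2,3,3a,8a-tetrahydroazulen-8(1H)-one | CC1=CC(=O)[C@@]2(C)CC[C@@](O)(C(C)C)[C@@H]2C=C1 | intermediate
21 | bis(pinacolato)diboron | CC1(C)OB(OC1(C)C)B1OC(C)(C)C(C)(C)O1 | starting material
22 | sodium perborate | [Na+].[O-]OB=O | starting material
23 | 4β-hydroxy-6α-(pinacolboryl)dauc-7-en-10-one (5α-H; C7=C8 alkene, C9 CH2) | CC1(C)OB(OC1(C)C)[C@H]2C=C(C)CC(=O)[C@@]3(C)CC[C@@](O)(C(C)C)[C@H]23 | intermediate
24 | 4β,6α-dihydroxydauc-7-en-10-one (5α-H; C7=C8 alkene, C9 CH2) | O[C@H]1C=C(C)CC(=O)[C@@]2(C)CC[C@@](O)(C(C)C)[C@H]12 | intermediate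
25 | (3R,3aS,4S,8aS)-3,4-dihydroxy-6,8a-dimethyl-3-(propan-2-yl)-2,3,3a,4,5,8a-hexahydroazulen-8(1H)-one | O[C@H]1CC(C)=CC(=O)[C@@]2(C)CC[C@@](O)(C(C)C)[C@H]12 | intermediate
26 | 4-methoxybenzoyl chloride | COc1ccc(C(=O)Cl)cc1 | starting material
27 | (3R,3aS,4S,8aS)-3-hydroxy-6,8a-dimethyl-8-oxo-3-(propan-2-yl)-1,2,3,3a,4,5,8,8a-octahydroazulen-4-yl 4-methoxybenzoate | COc1ccc(C(=O)O[C@H]2CC(C)=CC(=O)[C@@]3(C)CC[C@@](O)(C(C)C)[C@H]23)cc1 | target

Total step count: 12. Longest linear sequence: 12 steps (from 1).

**Steps most likely to fail**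

Step 10. The extended enolate may expel the tertiary C4 hydroxyl by vinylogous β-elimination, or protonation at C5 may not favour the trans-fused epimer. The fallback sets out from 19 and comes back at 27, bypassing steps 10 to 12. The tertiary allylic hydroxyl of 19 directs a VO(acac)2/tBuOOH epoxidation of C5=C6 to the 5β,6β-epoxy alcohol F1. Homolytic opening of F1 with Cp2TiCl (trivalent titanium, made from Cp2TiCl2 and Mn) in the presence of 1,4-cyclohexadiene cleaves the C5–O bond to the tertiary radical, which should take up hydrogen anti to the bulky C6 titanium alkoxide and give the 5α-H, 6β-alcohol F2. A Mitsunobu esterification of F2 with 4-methoxybenzoic acid (PPh3, DIAD) then installs the anisate with inversion at C6 and gives 27.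

Step 11. The boryl copper species may add 1,4 at C8, add too slowly to the hindered δ-carbon, or attack the face syn to the angular methyl. The fallback sets out from 20 and comes back at 25. Electrophilic epoxidation of the more electron-rich distal C6=C7 bond of 20 with mCPBA (NaHCO3, CH2Cl2), expected anti to the angular methyl, gives the 6α,7α-epoxide F3. Hydrogenolysis of this vinyl epoxide at the allylic C7–O bond with Pd2(dba)3/PBu3 and HCO2H/Et3N (zerovalent palladium, formate as hydride source), followed by brief base treatment to conjugate the alkene, gives 25.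

Step 8. The ketene may be captured by benzoate, amine or traces of water, or the silver carbenoid may react with the ring alkene, before the sterically demanding [3,3] shift onto the fully substituted C1 takes place. The fallback sets out from 11 and comes back at 18; it makes the same C10–C1 bond by a thermal divinylcyclopropane rearrangement at the alcohol oxidation level. Oxidation of 11 with Dess–Martin periodinane gives the cyclopropanecarbaldehyde F4. A boron-Wittig olefination of F4 with lithiated CH2(Bpin)2 gives the (E)-alkenyl pinacol boronate F5. Heating F5 in toluene (110 to 140 °C) gives the seven-membered allylic boronate F6. Oxidation of F6 with NaBO3 gives the allylic alcohol F7, and oxidation of F7 with Dess–Martin periodinane gives dienone 18.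

**Further compounds**

F1 | step 10 | 4β-hydroxy-5β,6β-epoxydauc-8-en-10-one | CC1=CC(=O)[C@@]2(C)CC[C@@](O)(C(C)C)[C@]23O[C@@H]3C1
F2 | step 10 | 4β,6β-dihydroxydauc-8-en-10-one (5α-H, C6 epimer of 25) | O[C@@H]1CC(C)=CC(=O)[C@@]2(C)CC[C@@](O)(C(C)C)[C@H]12
F3 | step 11 | 4β-hydroxy-6α,7α-epoxydauc-8-en-10-one (5α-H) | CC1=CC(=O)[C@@]2(C)CC[C@@](O)(C(C)C)[C@@H]2[C@H]3O[C@@H]13
F4 | step 8 | (1S,2S)-1-methyl-2-{(5R)-2-methyl-5-(propan-2-yl)-5-[(triethylsilyl)oxy]cyclopent-1-en-1-yl}cyclopropane-1-carbaldehyde | CC1=C([C@@H]2C[C@]2(C)C=O)[C@](O[Si](CC)(CC)CC)(C(C)C)CC1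
F5 | step 8 | (E)-alkenyl pinacol boronate (2-borylvinyl group on the methyl-bearing cyclopropane carbon, cis to the cyclopentenyl group) | CC1=C([C@@H]2C[C@]2(C)/C=C/B3OC(C)(C)C(C)(C)O3)[C@](O[Si](CC)(CC)CC)(C(C)C)CC1
F6 | step 8 | 10-(pinacolboryl)-4β-[(triethylsilyl)oxy]dauca-5,8-diene | CC1=C[C@@H](B2OC(C)(C)C(C)(C)O2)[C@@]3(C)CC[C@@](O[Si](CC)(CC)CC)(C(C)C)C3=CC1
F7 | step 8 | 4β-[(triethylsilyl)oxy]dauca-5,8-dien-10-ol | CC1=C[C@@H](O)[C@@]2(C)CC[C@@](O[Si](CC)(CC)CC)(C(C)C)C2=CC1
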